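The synthesis rests on the C3–C4 bond of the pyranone ring C. An enantioselective rhodium-catalysed intramolecular hydroacylation adds the formyl C–H bond of a fully substituted ring A benzaldehyde across the C2=C3 double bond of a 1-aryloxy-1-arylethene attached through O1, which closes ring C 6-endo and creates the C2 stereocentre in one atom-economic isomerisation. The step exploits that C2, carrying O1 and ring B, lies β to the C4 ketone, so ring C is a masked aldehyde plus enol ether. The achiral precursor is made by palladium-catalysed O-vinylation of bis-MOM-protected 3,5-diprenylphloroglucinaldehyde with a chromenyl vinyl triflate.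

Key step: step 6

Assumption: the sense of asymmetric induction in step 6 is not known for this substrate class; DTBM-SEGPHOS is to be used in the hand that a model cyclisation shows to be appropriate.

Step 1
Reactants: 1 4-hydroxyacetophenone; 2 1,1-diethoxy-3-methylbut-2-ene (prenal diethyl acetal)
Product: 4 1-(2,2-dimethyl-2H-chromen-6-yl)ethan-1-one, via ortho-quinone methide 3 (not isolated)
Conditions: 3-picoline (0.25 equiv), p-xylene, 140 °C, ethanol distilled off
Reagents that add atoms: none
Why: Pyridine-base-mediated chromenylation of a phenol by an α,β-unsaturated acetal: C-alkylation at one of the two equivalent ortho positions and loss of two molecules of ethanol give ortho-quinone methide 3, whose oxa-6π electrocyclisation closes the 2,2-dimethyl-2H-pyran ring.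

Step 2
Reactants: 4 1-(2,2-dimethyl-2H-chromen-6-yl)ethan-1-one
Product: 6 1-(2,2-dimethyl-2H-chromen-6-yl)ethenyl trifluoromethanesulfonate, via potassium enolate 5 (not isolated)
Conditions: KN(SiMe3)2, THF, −78 °C; then PhNTf2, −78 to 0 °C; used without prolonged storage
Reagents that add atoms: N-phenylbis(trifluoromethanesulfonimide), O=S(=O)(N(c1ccccc1)S(=O)(=O)C(F)(F)F)C(F)(F)F
Why: Kinetic deprotonation of the methyl ketone (one enolisable position only) and O-sulfonylation of enolate 5 by the triflimide is the standard enol triflate synthesis, and the chromene double bond is inert to the hindered amide base at low temperature.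

Step 3
Reactants: 7 2,4,6-trihydroxybenzaldehyde; 8 1-bromo-3-methylbut-2-ene (prenyl bromide, 2.2 equiv)
Product: 9 2,4,6-trihydroxy-3,5-bis(3-methylbut-2-en-1-yl)benzaldehyde
Conditions: 10% aq KOH, 0 °C to rt; chromatography
Reagents that add atoms: none
Why: Direct C-prenylation of an acylphloroglucinol: in aqueous alkali the ambident polyphenolate is alkylated on carbon at the only two ring C–H positions (C3 and C5, equivalent), so the 3,5-diprenyl compound should be the main dialkylation product after separation from mono- and over-alkylated material.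

Step 4
Reactants: 9 2,4,6-trihydroxy-3,5-bis(3-methylbut-2-en-1-yl)benzaldehyde
Product: 10 2-hydroxy-4,6-bis(methoxymethoxy)-3,5-bis(3-methylbut-2-en-1-yl)benzaldehyde
Conditions: MOMCl (2.2 equiv), i-Pr2NEt, CH2Cl2, 0 °C to rt
Reagents that add atoms: chloromethyl methyl ether, COCCl
Why: Base-mediated O-methoxymethylation of the para hydroxyl and of one of the two equivalent ortho hydroxyls; the remaining ortho hydroxyl is then locked in a hydrogen bond to the formyl oxygen and should stay free, as is usual for 2,4,6-trihydroxyaryl carbonyl compounds.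

Step 5
Reactants: 10 2-hydroxy-4,6-bis(methoxymethoxy)-3,5-bis(3-methylbut-2-en-1-yl)benzaldehyde; 6 1-(2,2-dimethyl-2H-chromen-6-yl)ethenyl trifluoromethanesulfonate
Product: 11 2-{[1-(2,2-dimethyl-2H-chromen-6-yl)ethenyl]oxy}-4,6-bis(methoxymethoxy)-3,5-bis(3-methylbut-2-en-1-yl)benzaldehyde
Conditions: Pd2(dba)3 (2.5 mol %), 2-di-tert-butylphosphino-2',4',6'-triisopropylbiphenyl (t-BuXPhos, 6 mol %), K3PO4, toluene, 80 °C; chromatography on Et3N-deactivated silica
Reagents that add atoms: none
Why: Palladium-catalysed C–O cross-coupling of a phenol with an enol triflate (Buchwald–Hartwig-type etherification): oxidative addition of zerovalent palladium into the vinyl C–OTf bond, exchange of triflate for phenoxide and C–O reductive elimination driven by the bulky biarylphosphine, with a weak phosphate base that spares the aldehyde and MOM ethers and limits elimination of the triflate to the alkyne.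

Step 6
Reactants: 11 2-{[1-(2,2-dimethyl-2H-chromen-6-yl)ethenyl]oxy}-4,6-bis(methoxymethoxy)-3,5-bis(3-methylbut-2-en-1-yl)benzaldehyde
Product: 12 (2S)-2-(2,2-dimethyl-2H-chromen-6-yl)-5,7-bis(methoxymethoxy)-6,8-bis(3-methylbut-2-en-1-yl)chroman-4-one
Conditions: [Rh(cod)Cl]2 (2.5 mol %), DTBM-SEGPHOS (5,5'-bis[di(3,5-di-tert-butyl-4-methoxyphenyl)phosphino]-4,4'-bi-1,3-benzodioxole, 5.5 mol %; the enantiomer that delivers the (2S)-chromanone), Na[B(3,5-(CF3)2C6H3)4] (5 mol %), 1,4-dioxane, 60 °C
Reagents that add atoms: none
Why: Proposed new method: oxidative addition of the formyl C–H bond to the cationic monovalent rhodium bisphosphine should give an acyl hydride of trivalent rhodium held by the neighbouring enol ether; the hydride migrates to C2 (polarised δ+ by O1 and carrying ring B) to give a seven-membered acyl–alkyl rhodacycle, and C–C reductive elimination forms the C3–C4 bond. The closest known reaction type is the rhodium-catalysed enantioselective endo hydroacylation of ortho-allylbenzaldehydes with a 1,1-disubstituted alkene, which gives 3-substituted tetralones; here O1 replaces the benzylic CH2 of the tether, a substrate class (aryl 1-arylvinyl ethers) on which it has not been shown. Ring C closes formally 6-endo-trig with respect to the C2=C3 alkene. The C2 stereocentre is set under catalyst control, the chiral bisphosphine selecting the enantiotopic face of the enol ether to which hydride is delivered. The step needs 6-endo over 5-exo closure and must outrun decarbonylation: the 5-exo path would require reductive elimination at a fully substituted carbon (giving a 2-aryl-2-methylbenzofuran-3-one), reversible hydride insertion should funnel material to the primary alkyl rhodium, and the two oxygens flanking the formyl group (O1 and the C5 MOM ether) should stabilise the acyl hydride. The prenyl and chromene alkenes are tri- and cis-disubstituted and cannot reach the acyl rhodium centre intramolecularly, so they should remain untouched.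

Step 7
Reactants: 12 (2S)-2-(2,2-dimethyl-2H-chromen-6-yl)-5,7-bis(methoxymethoxy)-6,8-bis(3-methylbut-2-en-1-yl)chroman-4-one
Product: 13 (2S)-2-(2,2-dimethyl-2H-chromen-6-yl)-5,7-dihydroxy-6,8-bis(3-methylbut-2-en-1-yl)chroman-4-one
Conditions: 2 M HCl in MeOH/THF, 0 °C to rt, monitored and quenched with aq NaHCO3
Reagents that add atoms: none
Why: Acid-catalysed solvolysis of the two MOM acetals (transacetalisation to dimethoxymethane), the C5 ether being activated by chelation to the C4 carbonyl; dilute acid at low temperature is chosen so that the prenyl groups, the chromene double bond and the C2 benzylic ether stereocentre are left untouched.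

Compound list
1 | 4-hydroxyacetophenone | CC(=O)c1ccc(O)cc1 | starting material
2 | 1,1-diethoxy-3-methylbut-2-ene | CCOC(OCC)C=C(C)C | starting material
3 | 4-acetyl-6-(3-methylbut-2-en-1-ylidene)cyclohexa-2,4-dien-1-one (ortho-quinone methide, not isolated) | CC(=O)C1=CC(=CC=C(C)C)C(=O)C=C1 | intermediate
4 | 1-(2,2-dimethyl-2H-chromen-6-yl)ethan-1-one | CC(=O)c1ccc2OC(C)(C)C=Cc2c1 | intermediate
5 | potassium 1-(2,2-dimethyl-2H-chromen-6-yl)ethen-1-olate (not isolated) | [K+].[O-]C(=C)c1ccc2OC(C)(C)C=Cc2c1 | intermediate
6 | 1-(2,2-dimethyl-2H-chromen-6-yl)ethenyl trifluoromethanesulfonate | C=C(OS(=O)(=O)C(F)(F)F)c1ccc2OC(C)(C)C=Cc2c1 | intermediate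
7 | 2,4,6-trihydroxybenzaldehyde | O=Cc1c(O)cc(O)cc1O | starting material
8 | 1-bromo-3-methylbut-2-ene | CC(C)=CCBr | starting material
9 | 2,4,6-trihydroxy-3,5-bis(3-methylbut-2-en-1-yl)benzaldehyde | O=Cc1c(O)c(CC=C(C)C)c(O)c(CC=C(C)C)c1O | intermediate
10 | 2-hydroxy-4,6-bis(methoxymethoxy)-3,5-bis(3-methylbut-2-en-1-yl)benzaldehyde | O=Cc1c(O)c(CC=C(C)C)c(OCOC)c(CC=C(C)C)c1OCOC | intermediate
11 | 2-{[1-(2,2-dimethyl-2H-chromen-6-yl)ethenyl]oxy}-4,6-bis(methoxymethoxy)-3,5-bis(3-methylbut-2-en-1-yl)benzaldehyde | O=Cc1c(OC(=C)c2ccc3OC(C)(C)C=Cc3c2)c(CC=C(C)C)c(OCOC)c(CC=C(C)C)c1OCOC | intermediate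
12 | (2S)-2-(2,2-dimethyl-2H-chromen-6-yl)-5,7-bis(methoxymethoxy)-6,8-bis(3-methylbut-2-en-1-yl)chroman-4-one | CC(C)=CCc1c(OCOC)c(CC=C(C)C)c2c(c1OCOC)C(=O)C[C@@H](c1ccc3c(c1)C=CC(C)(C)O3)O2 | intermediate
13 | (2S)-2-(2,2-dimethyl-2H-chromen-6-yl)-5,7-dihydroxy-6,8-bis(3-methylbut-2-en-1-yl)chroman-4-one | CC(C)=CCc1c(O)c(CC=C(C)C)c2c(c1O)C(=O)C[C@@H](c1ccc3c(c1)C=CC(C)(C)O3)O2 | target

Total step count: 7
Longest linear sequence: 5 steps (steps 3, 4, 5, 6, 7 from 7; equally steps 1, 2, 5, 6, 7 from 1)

Steps most likely to fail

Step 6 (bears the label). The acyl rhodium hydride may decarbonylate before the hindered, electron-rich enol ether inserts; insertion may take the 5-exo course; or the face selection at C2 may be poor. The fallback uses known carbene catalysis and sets out from ketone 4 and phenol 10, returning at 12. Ketone 4 is brominated at the methyl group with PhNMe3Br3 in THF at 0 °C to give 2-bromo-1-(2,2-dimethyl-2H-chromen-6-yl)ethan-1-one F1. Corey–Bakshi–Shibata reduction with catecholborane and the (S)-2-methyl-CBS-oxazaborolidine, expected to give the S alcohol as with other α-halo aryl ketones, gives (1S)-2-bromo-1-(2,2-dimethyl-2H-chromen-6-yl)ethan-1-ol F2. Mitsunobu etherification of 10 with F2 (PPh3, DIAD, toluene, 0 °C) should proceed with inversion to the (R)-configured β-bromo ether 2-{[(1R)-2-bromo-1-(2,2-dimethyl-2H-chromen-6-yl)ethyl]oxy}-4,6-bis(methoxymethoxy)-3,5-bis(3-methylbut-2-en-1-yl)benzaldehyde F3. An N-heterocyclic carbene (from 3-benzyl-5-(2-hydroxyethyl)-4-methylthiazolium chloride and DBU, THF, 40 °C) then converts the aldehyde into its Breslow intermediate, which displaces the primary bromide 6-exo-tet. This is the known carbene-catalysed route from 2-(2-haloethoxy)benzaldehydes to chroman-4-ones; it forms the same C3–C4 bond with the C2 stereocentre already in place and gives 12.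

Step 5. C–O reductive elimination may be slow because the phenoxide is di-ortho-substituted and can chelate palladium through its formyl group, and base may eliminate triflic acid from 6 to the aryl alkyne. The fallback avoids metal-mediated C–O bond formation, sets out from ketone 4 and phenol 10, and returns at 11. α-Bromo ketone F1 (made from 4 as above) is reduced with NaBH4 in MeOH at 0 °C to racemic 2-bromo-1-(2,2-dimethyl-2H-chromen-6-yl)ethan-1-ol F4. Mitsunobu etherification of 10 with F4 gives the racemic β-bromo ether 2-{[2-bromo-1-(2,2-dimethyl-2H-chromen-6-yl)ethyl]oxy}-4,6-bis(methoxymethoxy)-3,5-bis(3-methylbut-2-en-1-yl)benzaldehyde F5; loss of configuration is irrelevant here. E2 elimination of HBr with KOt-Bu in THF at 0 °C, through the acidic benzylic hydrogen, gives enol ether 11.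

Step 3. The polyphenolate may be over-alkylated to dearomatised gem-diprenyl cyclohexadienones, alkylated on oxygen, or stop at the mono-prenyl stage, so the desired compound may be a minor component. The fallback fixes the regiochemistry by cross-coupling, sets out from 7 and returns at 10, bypassing steps 3 and 4. Bromination of 7 at its two free ring positions (N-bromosuccinimide, 2 equiv, MeCN, 0 °C) gives 3,5-dibromo-2,4,6-trihydroxybenzaldehyde F6. Bis-methoxymethylation as in step 4 gives 3,5-dibromo-2-hydroxy-4,6-bis(methoxymethoxy)benzaldehyde F7. A twofold Suzuki–Miyaura coupling with 4,4,5,5-tetramethyl-2-(3-methylbut-2-en-1-yl)-1,3,2-dioxaborolane (Pd(OAc)2, an α-selective biaryl dialkylphosphine, aq K3PO4, THF, 40 °C) gives 10.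

Further compounds
F1 | step 6 | 2-bromo-1-(2,2-dimethyl-2H-chromen-6-yl)ethan-1-one | O=C(CBr)c1ccc2OC(C)(C)C=Cc2c1
F2 | step 6 | (1S)-2-bromo-1-(2,2-dimethyl-2H-chromen-6-yl)ethan-1-ol | O[C@H](CBr)c1ccc2OC(C)(C)C=Cc2c1
F3 | step 6 | 2-{[(1R)-2-bromo-1-(2,2-dimethyl-2H-chromen-6-yl)ethyl]oxy}-4,6-bis(methoxymethoxy)-3,5-bis(3-methylbut-2-en-1-yl)benzaldehyde | O=Cc1c(O[C@@H](CBr)c2ccc3OC(C)(C)C=Cc3c2)c(CC=C(C)C)c(OCOC)c(CC=C(C)C)c1OCOC
F4 | step 5 | rac-2-bromo-1-(2,2-dimethyl-2H-chromen-6-yl)ethan-1-ol | OC(CBr)c1ccc2OC(C)(C)C=Cc2c1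
F5 | step 5 | rac-2-{[2-bromo-1-(2,2-dimethyl-2H-chromen-6-yl)ethyl]oxy}-4,6-bis(methoxymethoxy)-3,5-bis(3-methylbut-2-en-1-yl)benzaldehyde | O=Cc1c(OC(CBr)c2ccc3OC(C)(C)C=Cc3c2)c(CC=C(C)C)c(OCOC)c(CC=C(C)C)c1OCOC
F6 | step 3 | 3,5-dibromo-2,4,6-trihydroxybenzaldehyde | O=Cc1c(O)c(Br)c(O)c(Br)c1O
F7 | step 3 | 3,5-dibromo-2-hydroxy-4,6-bis(methoxymethoxy)benzaldehyde | O=Cc1c(O)c(Br)c(OCOC)c(Br)c1OCOC
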